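## Structural features

The target is a flavone: benzene ring A is fused through C4a–C8a to the 4-pyranone ring C, which carries the 4-methoxyphenyl ring B at C2 and a methoxy group at C3. There is no stereocentre. Ring A is hexasubstituted and carries four neighbouring oxygens in four different states: 5-OH (hydrogen-bonded to the C4 carbonyl), 6-OMe, 7-OH and the 8-O-isovalerate. The fragile element is the aryl ester at O8 next to the free, acidic 7-OH: bases and nucleophiles can cleave it or move the acyl group to O7, and any intermediate with O5 and O8 both free is a 5,8-hydroquinone that air can oxidise. The real difficulty is therefore the differentiation of four contiguous ring A oxygens and the placing of the acyl group on O8 alone, not the carbon skeleton. The key step exploits the fact that O1, C2, C3 with its oxygen, C4, C4a, C8a and the exocyclic C8 with its oxygen are the atoms of kojic acid: the C8 methylene on C8a is gamma to the C4 carbonyl and is a vinylogous carbon acid, so only C5, C6 and C7 must be added, as a methoxymalonyl chain on C4a, before a C7–C8 ester condensation closes ring A. Each ring A oxygen then arrives in its own state (5-OH from a ketone, 6-OMe from the chain, 7-OH from the ester carbonyl, 8-OBn from the ether), so no polyphenol has to be protected selectively. The constitutions of the cyclisation precursor and of its product were checked atom by atom against the target and are kept (methyl ester, benzyl ether); what is changed is the way to the precursor, which avoids offering a C–H acidic acid chloride to a basic organomagnesium, and the endgame, in which only O7 needs a temporary group.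

## Logic of the disconnections

21 from 20. The O7–CH2 acetal bond is cut last. The free 7-OH next to the 8-ester is thus revealed only when no base or nucleophile is left in the sequence. The forward step must be a non-nucleophilic acid cleavage that leaves the aryl ester in place.

20 from 18 and 19. The O8–acyl bond is cut. In 18 the 5-OH is tied to the C4 carbonyl and O7 is blocked, so the 8-OH is the only phenol that acylates readily. The demand is close control of the amount of 19 and exclusion of air, because 18 is a 5,8-hydroquinone.

18 from 17, and 17 from 16. The O8–benzyl bond and then the O7–methoxymethyl bond are cut. The benzyl group has to be on O8 because it travels on the C8 methylene from the start; the group on O7 must therefore survive hydrogenolysis and must not migrate to a neighbouring phenol, which rules out silyl and acyl groups. Only O7 is protected: it is the most acidic phenol of 16, and the chelated 5-OH is left alone.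

16 from 14 through 15. The C7–C8 bond of ring A is cut. A hexasubstituted benzene with four differentiated oxygens becomes a trisubstituted pyranone with a three-carbon chain, and the oxygen pattern is written into that chain. The forward step needs a second deprotonation at the C8 methylene of the keto ester enolate and carbon acylation in a six-membered mode.

14 from 10 (through 13) and 12; 12 from 11. The C5–C6 bond is cut, the retron being a beta-keto ester. A decarboxylative Claisen condensation of a magnesium malonate half-ester enolate is chosen because it needs only an amine base, so the C8 methylene is not touched before the key step. An acyl imidazolide is preferred to an acid chloride, which could lactonise onto the benzyloxymethyl oxygen with loss of the benzyl group. The half-ester salt 12 comes from 11 by hydrolysis of one of two equivalent esters.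

10 from 8 through 9; 8 from 7. The C4a–C5 bond is cut to a pyranonyl organomagnesium and CO2, an electrophile without acidic hydrogen; the C4a–I bond is then cut. The forward demands are iodination at the only ring C–H of 7 in preference to the anisyl ring, and an iodine–magnesium exchange cold enough that the organometallic neither abstracts a C8 proton nor opens the ring.

7 from 5 and 6. The C2–C1' bond between rings C and B is cut (Suzuki–Miyaura). The bromide of 5 is a vinylogous acyl bromide and is highly reactive toward zerovalent palladium; the demand is a base system that does not hydrolyse it.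

5 from 3 and 4; 3 from 2; 2 from 1. The O–benzyl, O–methyl and C2–Br bonds are cut in turn. Bromination comes first because the free enol of 1 directs the electrophile to its only ortho carbon. Methylation of the acidic enol follows, and the primary alcohol is benzylated last under neutral conditions so that no alkoxide meets the reactive C–Br bond.

## Other disconnections considered

Alternative 1: Ring A is cut at C8–C8a, and C4a–C5 is traced back to the addition of a pyranonyl metal to a squarate. In the forward sense a pyranone lacking C8, metallated at the future C4a, would add to the mixed squarate 3-tert-butoxy-4-methoxycyclobut-3-ene-1,2-dione A1. This would give the carbinol 2-tert-butoxy-4-hydroxy-3-methoxy-4-[5-methoxy-6-(4-methoxyphenyl)-4-oxo-4H-pyran-3-yl]cyclobut-2-en-1-one A2 (racemic; the stereocentre is lost later). Heating A2 would open the four-membered ring to a dienylketene, whose ketene carbon closes by 6π electrocyclisation onto the pyranone C–H carbon next to O1; tautomerisation gives 7-tert-butoxy-5,8-dihydroxy-3,6,4'-trimethoxyflavone A3.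
- In favour: the ring expansion is thermal, needs no reagent and is well precedented for aryl and heteroaryl cyclobutenones. On mechanistic precedent it is better than the chosen key step. A3 has O8 free, O5 chelated and O7 masked, so the endgame would be two steps (acylation, acid removal of tert-butyl) against four; this is also better.
- Against: the two carbonyls of A1 differ only in a remote alkoxy group, so the regiochemistry of addition is not secured, and the wrong adduct exchanges 6-OMe and 7-O-tert-butyl. The tert-butyl ether may be lost at the thermolysis temperature, which would erase the O7/O8 distinction. A3 is an electron-rich hydroquinone that air oxidises. The pyranone partner must be metallated beside an acidic, unsubstituted C–H. The last step again puts acid next to the aryl ester, which is equal to the chosen plan.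
- Comparison: both plans build ring A on a finished ring C. The chosen plan fixes the 6-OMe/7-OH pattern by the constitution of the chain, whereas this one rests on a regioselective addition. The total step count would be similar or slightly lower.

Alternative 2: Ring C is cut at C4–C4a. The phenol 2-(allyloxy)-3,5-bis(benzyloxy)-4-methoxyphenol A4 would be converted into the enol ether acid (2E)-3-[2-(allyloxy)-3,5-bis(benzyloxy)-4-methoxyphenoxy]-2-methoxy-3-(4-methoxyphenyl)prop-2-enoic acid A5. Activation of A5 with trifluoroacetic anhydride would acylate the only free arene carbon and give 8-(allyloxy)-5,7-bis(benzyloxy)-3,6,4'-trimethoxyflavone A6.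
- In favour: intramolecular Friedel–Crafts closure of chromones is classical, and with a single free position there is no regiochemical question; in precedent this is better than the chosen key step. A6 is fully differentiated, so the endgame (deallylation with zerovalent palladium, acylation, global hydrogenolysis) is three steps and ends under neutral conditions; this is better by one step and by a gentler last step.
- Against: the differentiation problem is only moved into A4, a pentaoxygenated benzene with four kinds of oxygen substituent that needs a long sequence of selective protections. A5 is a tetrasubstituted enol ether that must have the carboxyl group cis to the aryloxy group, and a hindered phenoxide is a poor partner for making it. The strongly acidic activation may also cleave allyl or benzyl ethers on so electron-rich a ring.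
- Comparison: the ring-forming step is safer, but the overall route is clearly longer than the kojic acid route, in which ring C and two of its oxygens are bought ready-made.

Alternative 3: Ring C is cut at O1–C8a. The acylquinone 5-(benzyloxy)-6-methoxy-2-[2-methoxy-3-(4-methoxyphenyl)-3-oxopropanoyl]cyclohexa-2,5-diene-1,4-dione A7, made by oxidation of the corresponding hydroquinone, would take up the enol oxygen of its diketone chain at the unsubstituted quinone carbon. This 6-endo oxa-Michael addition, followed by tautomerisation, gives 7-(benzyloxy)-5,8-dihydroxy-3,6,4'-trimethoxyflavone A8.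
- In favour: the closure is redox-neutral, and the lone free quinone carbon fixes the regiochemistry. A8 has O8 free, O5 chelated and O7 benzylated, so two steps finish the synthesis (acylation, then neutral hydrogenolysis); this endgame is better than the chosen one.
- Against: acylquinones are strong, unselective electrophiles, and A7 also carries an enolisable 2-methoxy-1,3-diketone that is open to retro-Claisen cleavage. Its formation by oxidation must spare the anisyl ketone enol, and redox exchange between A7 and A8 can divert material to a flavone quinone. The hydroquinone precursor still requires a tetraoxygenated acetophenone with a differentiated oxygen pattern.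
- Comparison: conjugate addition of oxygen to quinones is a known type, which the chosen key step is not. The overall step count is comparable. The chosen plan is preferred because its oxygen pattern comes from cheap building blocks and not from arene protecting-group work.

Key step: step 9

Remark on the chemistry: the target has no stereocentre, so no stereochemical assumption is needed. Ring atoms of the pyranone intermediates are called by the flavone locants they become (O1, C2, C3, C4, C4a, C8a, exocyclic C8), while compound names use pyranone locants.

## Route

Step 1
Reactants: 1 kojic acid (5-hydroxy-2-(hydroxymethyl)-4H-pyran-4-one)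
Product: 2 2-bromo-3-hydroxy-6-(hydroxymethyl)-4H-pyran-4-one (bromine on the future C2)
Conditions: NBS (1.05 equiv), MeCN/DMF, 0 °C to rt
Reagents that add atoms: N-bromosuccinimide, O=C1CCC(=O)N1Br
Why: Electrophilic bromination of the free enol, which directs to its only ortho carbon, the position at which kojic acid also undergoes Mannich and hydroxymethylation reactions; it is done before O-methylation to keep this directing effect.

Step 2
Reactants: 2 2-bromo-3-hydroxy-6-(hydroxymethyl)-4H-pyran-4-one
Product: 3 2-bromo-6-(hydroxymethyl)-3-methoxy-4H-pyran-4-one
Conditions: MeI, K2CO3, acetone, rt to 40 °C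
Reagents that add atoms: iodomethane, CI
Why: Williamson etherification; carbonate ionises only the acidic enol (phenol-like) and not the primary alcohol, so O-methylation should be selective and sets the future 3-OMe.

Step 3
Reactants: 3 2-bromo-6-(hydroxymethyl)-3-methoxy-4H-pyran-4-one; 4 benzyl bromide
Product: 5 6-[(benzyloxy)methyl]-2-bromo-3-methoxy-4H-pyran-4-one
Conditions: 4 (1.5 equiv), Ag2O (1.5 equiv), CH2Cl2, rt, dark
Reagents that add atoms: none
Why: Silver-oxide-mediated benzylation of a primary alcohol under neutral conditions; no alkoxide is formed, so the vinylogous acyl bromide is not displaced by addition–elimination.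

Step 4
Reactants: 5 6-[(benzyloxy)methyl]-2-bromo-3-methoxy-4H-pyran-4-one; 6 4-methoxyphenylboronic acid
Product: 7 6-[(benzyloxy)methyl]-3-methoxy-2-(4-methoxyphenyl)-4H-pyran-4-one
Conditions: Pd(dppf)Cl2 (5 mol %), K3PO4, dioxane/H2O (10:1), 80 °C
Reagents that add atoms: none
Why: Suzuki–Miyaura coupling; the C–Br bond beta to the carbonyl and alpha to the ring oxygen adds readily to zerovalent palladium, and the mild phosphate base with little water limits hydrolysis of the bromide.

Step 5
Reactants: 7 6-[(benzyloxy)methyl]-3-methoxy-2-(4-methoxyphenyl)-4H-pyran-4-one
Product: 8 2-[(benzyloxy)methyl]-3-iodo-5-methoxy-6-(4-methoxyphenyl)-4H-pyran-4-one (iodine on the future C4a)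
Conditions: I2 (0.6 equiv), (NH4)2Ce(NO3)6 (1.1 equiv), MeCN, 50 °C
Reagents that add atoms: iodine, II
Why: Oxidative electrophilic iodination at the only ring C–H, the alpha carbon of the vinylogous ester, which is the position iodinated in flavones and chromones by this reagent pair; the anisyl ring is deactivated by conjugation with the pyranone.

Step 6
Reactants: 8 2-[(benzyloxy)methyl]-3-iodo-5-methoxy-6-(4-methoxyphenyl)-4H-pyran-4-one
Product: 10 2-[(benzyloxy)methyl]-5-methoxy-6-(4-methoxyphenyl)-4-oxo-4H-pyran-3-carboxylic acid, via pyranonylmagnesium chloride 9 (not isolated)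
Conditions: iPrMgCl·LiCl (1.1 equiv), THF, −40 °C, 20 min; CO2 (g), −40 °C to rt; 1 M HCl
Reagents that add atoms: carbon dioxide, O=C=O
Why: Iodine–magnesium exchange on an alpha-iodo enone of the 3-iodochromone class, then carboxylation; CO2 is small, fast and carries no acidic hydrogen, so the basic organometallic is consumed before it can abstract a C8 proton.

Step 7
Reactants: 11 dimethyl methoxymalonate
Product: 12 potassium 2,3-dimethoxy-3-oxopropanoate (potassium methyl methoxymalonate)
Conditions: KOH (1.0 equiv), MeOH, 0 °C to rt; concentrate, triturate with Et2O
Reagents that add atoms: potassium hydroxide, [K+].[OH-]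
Why: Monosaponification of a symmetrical malonate; the carboxylate formed first slows hydrolysis of the second ester, so one equivalent of hydroxide should stop at the half-ester salt.

Step 8
Reactants: 10 2-[(benzyloxy)methyl]-5-methoxy-6-(4-methoxyphenyl)-4-oxo-4H-pyran-3-carboxylic acid; 12 potassium 2,3-dimethoxy-3-oxopropanoate
Product: 14 methyl 3-{2-[(benzyloxy)methyl]-5-methoxy-6-(4-methoxyphenyl)-4-oxo-4H-pyran-3-yl}-2-methoxy-3-oxopropanoate (racemic at the methoxy-bearing carbon, enolisable), via acyl imidazolide 13 (not isolated)
Conditions: 1,1'-carbonyldiimidazole (1.1 equiv), THF, rt; then 12 (2 equiv), MgCl2 (2 equiv), Et3N (3 equiv), MeCN, rt to 45 °C; 1 M HCl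
Reagents that add atoms: none
Why: Decarboxylative Claisen condensation of the Masamune–Brooks type: the magnesium enolate of the half-ester is C-acylated by the imidazolide and loses CO2 to give the beta-keto ester. Only an amine base is present, so the C8 methylene stays untouched, and the imidazolide is too weak an electrophile to lactonise onto the benzyloxymethyl oxygen.

Step 9
Reactants: 14 methyl 3-{2-[(benzyloxy)methyl]-5-methoxy-6-(4-methoxyphenyl)-4-oxo-4H-pyran-3-yl}-2-methoxy-3-oxopropanoate
Product: 16 8-(benzyloxy)-5,7-dihydroxy-3,6,4'-trimethoxyflavone, via dilithium dianion 15 (not isolated)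
Conditions: LiN(SiMe3)2 (3.5 equiv), THF (0.02 M), −78 °C to rt; 1 M HCl
Reagents that add atoms: none
Why: Proposed new method: the first equivalent of LiN(SiMe3)2 removes the C6 methine proton to give the keto ester enolate, and a second equivalent removes a proton from the C8 methylene, which is acidified vinylogously through C8a=C4a by the C4 and C5 carbonyls, so that dianion 15 forms. The C8 terminus of this dienolate then attacks the ester carbonyl C7 in a 6-(enolendo)-exo-trig closure that forms C7–C8 and ring A; methoxide leaves, and two enolisations give the aromatic 5,7-bis-phenoxide, which makes the sequence irreversible. The closest known reaction types are Dieckmann and Claisen aromatisations of polycarbonyl esters and the gamma-deprotonation and acylation of 2-alkyl-4-pyranones and 2-methylchromones; new is their union with a benzyloxymethyl donor and a keto ester enolate as acceptor. No stereocentre is created, and the one at C6 of 14 is erased on aromatisation. The step needs carbon acylation at C8 in preference to closure through O4, intermolecular condensation and addition of base at C2: closure through O4 would give a six-membered enol lactone that liberated methoxide can reopen, whereas the carbon path is drained by aromatisation; high dilution suppresses intermolecular reaction, the hindered amide does not add to the pyranone, and attack through C4a would need a four-membered ring. Lithium bridging O4 and O5 is expected to hold the chain on the side of C8, as the hydrogen bond does in the product.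

Step 10
Reactants: 16 8-(benzyloxy)-5,7-dihydroxy-3,6,4'-trimethoxyflavone
Product: 17 8-(benzyloxy)-5-hydroxy-3,6,4'-trimethoxy-7-(methoxymethoxy)flavone
Conditions: MOMCl (1.2 equiv), iPr2NEt, CH2Cl2, 0 °C to rt
Reagents that add atoms: chloromethyl methyl ether, COCCl
Why: Selective acetal protection of the most acidic phenol (7-OH, para to the C4 carbonyl); the 5-OH is held in the hydrogen bond to C4=O and should not react with a small excess of reagent.

Step 11
Reactants: 17 8-(benzyloxy)-5-hydroxy-3,6,4'-trimethoxy-7-(methoxymethoxy)flavone
Product: 18 5,8-dihydroxy-3,6,4'-trimethoxy-7-(methoxymethoxy)flavone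
Conditions: H2 (1 atm), Pd/C (10 wt %), EtOAc, rt; filter under argon and use at once
Reagents that add atoms: none
Why: Hydrogenolysis of the benzyl aryl ether; the acetal, the methyl ethers and the tetrasubstituted C2=C3 bond are inert, and the 5,8-hydroquinone formed is kept from air and taken on directly.

Step 12
Reactants: 18 5,8-dihydroxy-3,6,4'-trimethoxy-7-(methoxymethoxy)flavone; 19 isovaleryl chloride (3-methylbutanoyl chloride)
Product: 20 5-hydroxy-3,6,4'-trimethoxy-7-(methoxymethoxy)flavon-8-yl 3-methylbutanoate
Conditions: 19 (1.1 equiv), pyridine, CH2Cl2, 0 °C, argon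
Reagents that add atoms: none
Why: Acylation of the only non-chelated phenol; the 5-OH is deactivated by its hydrogen bond and O7 is blocked, so one equivalent of acid chloride should give the 8-ester alone.

Step 13
Reactants: 20 5-hydroxy-3,6,4'-trimethoxy-7-(methoxymethoxy)flavon-8-yl 3-methylbutanoate
Product: 21 5,7,8-trihydroxy-3,6,4'-trimethoxyflavone 8-isovalerate (target)
Conditions: CF3CO2H/CH2Cl2 (1:5), 0 °C to rt; wash with pH 6–7 buffer
Reagents that add atoms: none
Why: Acid cleavage of an aryl methoxymethyl acetal in a non-nucleophilic medium, so the aryl ester meets neither base nor alcohol; the acyl group is also expected to prefer O8 thermodynamically, because the 7-OH is the more acidic phenol and is conjugated with the C4 carbonyl.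

## Compound list

1 | kojic acid (5-hydroxy-2-(hydroxymethyl)-4H-pyran-4-one) | O=c1cc(CO)occ1O | starting material
2 | 2-bromo-3-hydroxy-6-(hydroxymethyl)-4H-pyran-4-one | O=c1cc(CO)oc(Br)c1O | intermediate
3 | 2-bromo-6-(hydroxymethyl)-3-methoxy-4H-pyran-4-one | COc1c(Br)oc(CO)cc1=O | intermediate
4 | benzyl bromide | BrCc1ccccc1 | starting material
5 | 6-[(benzyloxy)methyl]-2-bromo-3-methoxy-4H-pyran-4-one | COc1c(Br)oc(COCc2ccccc2)cc1=O | intermediate
6 | 4-methoxyphenylboronic acid | COc1ccc(B(O)O)cc1 | starting material
7 | 6-[(benzyloxy)methyl]-3-methoxy-2-(4-methoxyphenyl)-4H-pyran-4-one | COc1ccc(cc1)-c1oc(COCc2ccccc2)cc(=O)c1OC | intermediate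
8 | 2-[(benzyloxy)methyl]-3-iodo-5-methoxy-6-(4-methoxyphenyl)-4H-pyran-4-one | COc1ccc(cc1)-c1oc(COCc2ccccc2)c(I)c(=O)c1OC | intermediate
9 | {2-[(benzyloxy)methyl]-5-methoxy-6-(4-methoxyphenyl)-4-oxo-4H-pyran-3-yl}magnesium chloride (LiCl complex, not isolated) | COc1ccc(cc1)-c1oc(COCc2ccccc2)c([Mg]Cl)c(=O)c1OC | intermediate
10 | 2-[(benzyloxy)methyl]-5-methoxy-6-(4-methoxyphenyl)-4-oxo-4H-pyran-3-carboxylic acid | COc1ccc(cc1)-c1oc(COCc2ccccc2)c(C(=O)O)c(=O)c1OC | intermediate
11 | dimethyl methoxymalonate | COC(C(=O)OC)C(=O)OC | starting material
12 | potassium 2,3-dimethoxy-3-oxopropanoate | COC(C(=O)OC)C(=O)[O-].[K+] | intermediate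
13 | {2-[(benzyloxy)methyl]-5-methoxy-6-(4-methoxyphenyl)-4-oxo-4H-pyran-3-yl}(1H-imidazol-1-yl)methanone (not isolated) | COc1ccc(cc1)-c1oc(COCc2ccccc2)c(C(=O)n2ccnc2)c(=O)c1OC | intermediate
14 | methyl 3-{2-[(benzyloxy)methyl]-5-methoxy-6-(4-methoxyphenyl)-4-oxo-4H-pyran-3-yl}-2-methoxy-3-oxopropanoate (racemic) | COc1ccc(cc1)-c1oc(COCc2ccccc2)c(C(=O)C(OC)C(=O)OC)c(=O)c1OC | intermediate
15 | dilithium salt of the dianion of 14 (C6 enolate and C8 carbanion, not isolated) | [Li+].[Li+].COC(=O)C(OC)=C([O-])c1c([CH-]OCc2ccccc2)oc(-c2ccc(OC)cc2)c(OC)c1=O | intermediate
16 | 8-(benzyloxy)-5,7-dihydroxy-3,6,4'-trimethoxyflavone | COc1ccc(-c2oc3c(OCc4ccccc4)c(O)c(OC)c(O)c3c(=O)c2OC)cc1 | intermediate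
17 | 8-(benzyloxy)-5-hydroxy-3,6,4'-trimethoxy-7-(methoxymethoxy)flavone | COCOc1c(OC)c(O)c2c(=O)c(OC)c(-c3ccc(OC)cc3)oc2c1OCc1ccccc1 | intermediate
18 | 5,8-dihydroxy-3,6,4'-trimethoxy-7-(methoxymethoxy)flavone | COCOc1c(OC)c(O)c2c(=O)c(OC)c(-c3ccc(OC)cc3)oc2c1O | intermediate
19 | isovaleryl chloride (3-methylbutanoyl chloride) | CC(C)CC(=O)Cl | starting material
20 | 5-hydroxy-3,6,4'-trimethoxy-7-(methoxymethoxy)flavon-8-yl 3-methylbutanoate | COCOc1c(OC)c(O)c2c(=O)c(OC)c(-c3ccc(OC)cc3)oc2c1OC(=O)CC(C)C | intermediate
21 | 5,7,8-trihydroxy-3,6,4'-trimethoxyflavone 8-isovalerate | COc1ccc(-c2oc3c(OC(=O)CC(C)C)c(O)c(OC)c(O)c3c(=O)c2OC)cc1 | target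

## Step count and least certain steps

Total: 13 steps. Longest linear sequence: 12 steps (steps 1–6 and 8–13 from kojic acid); step 7 is a one-step side branch.

Step 9 (key step, new method). The likely failures are:
- the second deprotonation may stall at the keto ester enolate;
- the chelated enolate may hold the ester away from C8;
- closure through O4 may dominate and give the enol lactone;
- intermolecular condensation may occur;
- liberated methoxide may add to the pyranone and open it.

The fallback uses known reaction types and moves the ring closure to C5–C6. From acid 10, esterification (MeI, K2CO3, DMF) would give methyl 2-[(benzyloxy)methyl]-5-methoxy-6-(4-methoxyphenyl)-4-oxo-4H-pyran-3-carboxylate F1. Gamma-deprotonation of F1 with LiN(SiMe3)2 at −78 °C and acylation of the C8 carbanion with the Weinreb amide of methoxyacetic acid (the known intermolecular acylation of 2-alkylpyranone anions) would give methyl 2-[1-(benzyloxy)-3-methoxy-2-oxopropyl]-5-methoxy-6-(4-methoxyphenyl)-4-oxo-4H-pyran-3-carboxylate F2 (racemic). Treatment of F2 with excess LiN(SiMe3)2 or NaH in THF would form the dianion, whose terminal methoxymethyl carbon attacks the ring ester in a classical Claisen aromatisation. This comes back to the route at 16.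

Step 5. Iodination may go to the anisyl ring ortho to its methoxy group, or tetravalent cerium may oxidise the benzylic ether. The fallback halogenates before ring B is present. From 5, iodination at its only ring C–H would give 2-[(benzyloxy)methyl]-6-bromo-3-iodo-5-methoxy-4H-pyran-4-one F3. Selective iodine–magnesium exchange at −78 °C and carboxylation would give 2-[(benzyloxy)methyl]-6-bromo-5-methoxy-4-oxo-4H-pyran-3-carboxylic acid F4. Suzuki–Miyaura coupling of F4 with 6 (one extra equivalent of base) comes back to the route at 10.

Step 6. The organomagnesium 9 may take a proton from the acidic C8 methylene of a second molecule, which returns 7, or it may open the ring by beta-elimination of the ring oxygen if it warms. The fallback avoids a basic organometallic: from 8, hydroxycarbonylation under zerovalent palladium catalysis (Pd(OAc)2, a bisphosphine, CO at 1 atm, KOAc, DMF/H2O, 70 °C) would give 10 directly.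

Step 8. Acylation may be slow, because the imidazolide is flanked by the C4 carbonyl and the benzyloxymethyl group and the enolate is alpha-substituted. Premature decarboxylation of the half-ester, or lactonisation of the activated acid with loss of the benzyl group, may then take over. The fallback builds the chain through an aldehyde. From 8, iodine–magnesium exchange and quenching with DMF would give 2-[(benzyloxy)methyl]-5-methoxy-6-(4-methoxyphenyl)-4-oxo-4H-pyran-3-carbaldehyde F5. Aldol addition of the lithium enolate of methyl methoxyacetate at −78 °C would give methyl 3-{2-[(benzyloxy)methyl]-5-methoxy-6-(4-methoxyphenyl)-4-oxo-4H-pyran-3-yl}-3-hydroxy-2-methoxypropanoate F6 (mixture of diastereomers). Oxidation of F6 with Dess–Martin periodinane comes back to the route at 14.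

Step 13. During acetal cleavage the acyl group may migrate from O8 to O7 or be lost by solvolysis, and the released methoxymethyl cation may alkylate ring B. The fallback changes the protecting-group order so that the last step is a neutral hydrogenolysis. From 16, hydrogenolysis would give 5,7,8-trihydroxy-3,6,4'-trimethoxyflavone F7 (handled under argon). Selective benzylation of its most acidic phenol (BnBr, KHCO3, DMF) would give 7-(benzyloxy)-5,8-dihydroxy-3,6,4'-trimethoxyflavone F8. Acylation of F8 with 19 would give 7-(benzyloxy)-5-hydroxy-3,6,4'-trimethoxyflavon-8-yl 3-methylbutanoate F9. Hydrogenolysis of F9 (H2, Pd/C, EtOAc) comes back to the route at 21.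

## Further compounds

F1 | step 9 | methyl 2-[(benzyloxy)methyl]-5-methoxy-6-(4-methoxyphenyl)-4-oxo-4H-pyran-3-carboxylate | COc1ccc(cc1)-c1oc(COCc2ccccc2)c(C(=O)OC)c(=O)c1OC
F2 | step 9 | methyl 2-[1-(benzyloxy)-3-methoxy-2-oxopropyl]-5-methoxy-6-(4-methoxyphenyl)-4-oxo-4H-pyran-3-carboxylate (racemic) | COCC(=O)C(OCc1ccccc1)c1oc(-c2ccc(OC)cc2)c(OC)c(=O)c1C(=O)OC
F3 | step 5 | 2-[(benzyloxy)methyl]-6-bromo-3-iodo-5-methoxy-4H-pyran-4-one | COc1c(Br)oc(COCc2ccccc2)c(I)c1=O
F4 | step 5 | 2-[(benzyloxy)methyl]-6-bromo-5-methoxy-4-oxo-4H-pyran-3-carboxylic acid | COc1c(Br)oc(COCc2ccccc2)c(C(=O)O)c1=O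
F0 | step 6 | none | none
F5 | step 8 | 2-[(benzyloxy)methyl]-5-methoxy-6-(4-methoxyphenyl)-4-oxo-4H-pyran-3-carbaldehyde | COc1ccc(cc1)-c1oc(COCc2ccccc2)c(C=O)c(=O)c1OC
F6 | step 8 | methyl 3-{2-[(benzyloxy)methyl]-5-methoxy-6-(4-methoxyphenyl)-4-oxo-4H-pyran-3-yl}-3-hydroxy-2-methoxypropanoate (mixture of diastereomers, racemic) | COc1ccc(cc1)-c1oc(COCc2ccccc2)c(C(O)C(OC)C(=O)OC)c(=O)c1OC
F7 | step 13 | 5,7,8-trihydroxy-3,6,4'-trimethoxyflavone | COc1ccc(-c2oc3c(O)c(O)c(OC)c(O)c3c(=O)c2OC)cc1
F8 | step 13 | 7-(benzyloxy)-5,8-dihydroxy-3,6,4'-trimethoxyflavone | COc1ccc(-c2oc3c(O)c(OCc4ccccc4)c(OC)c(O)c3c(=O)c2OC)cc1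
F9 | step 13 | 7-(benzyloxy)-5-hydroxy-3,6,4'-trimethoxyflavon-8-yl 3-methylbutanoate | COc1ccc(-c2oc3c(OC(=O)CC(C)C)c(OCc4ccccc4)c(OC)c(O)c3c(=O)c2OC)cc1
A1 | alternative 1 | 3-tert-butoxy-4-methoxycyclobut-3-ene-1,2-dione | COC1=C(OC(C)(C)C)C(=O)C1=O
A2 | alternative 1 | 2-tert-butoxy-4-hydroxy-3-methoxy-4-[5-methoxy-6-(4-methoxyphenyl)-4-oxo-4H-pyran-3-yl]cyclobut-2-en-1-one (racemic) | COC1=C(OC(C)(C)C)C(=O)C1(O)c1coc(-c2ccc(OC)cc2)c(OC)c1=O
A3 | alternative 1 | 7-tert-butoxy-5,8-dihydroxy-3,6,4'-trimethoxyflavone | COc1ccc(-c2oc3c(O)c(OC(C)(C)C)c(OC)c(O)c3c(=O)c2OC)cc1
A4 | alternative 2 | 2-(allyloxy)-3,5-bis(benzyloxy)-4-methoxyphenol | C=CCOc1c(O)cc(OCc2ccccc2)c(OC)c1OCc1ccccc1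
A5 | alternative 2 | (2E)-3-[2-(allyloxy)-3,5-bis(benzyloxy)-4-methoxyphenoxy]-2-methoxy-3-(4-methoxyphenyl)prop-2-enoic acid | COC(/C(O)=O)=C(/Oc1cc(OCc2ccccc2)c(OC)c(OCc2ccccc2)c1OCC=C)c1ccc(OC)cc1
A6 | alternative 2 | 8-(allyloxy)-5,7-bis(benzyloxy)-3,6,4'-trimethoxyflavone | C=CCOc1c(OCc2ccccc2)c(OC)c(OCc2ccccc2)c2c(=O)c(OC)c(-c3ccc(OC)cc3)oc12
A7 | alternative 3 | 5-(benzyloxy)-6-methoxy-2-[2-methoxy-3-(4-methoxyphenyl)-3-oxopropanoyl]cyclohexa-2,5-diene-1,4-dione (racemic, enolisable) | COc1ccc(cc1)C(=O)C(OC)C(=O)C1=CC(=O)C(OCc2ccccc2)=C(OC)C1=O
A8 | alternative 3 | 7-(benzyloxy)-5,8-dihydroxy-3,6,4'-trimethoxyflavone | COc1ccc(-c2oc3c(O)c(OCc4ccccc4)c(OC)c(O)c3c(=O)c2OC)cc1
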